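The closed, stirred vessel of the teal run and the new flask differ in their reagent charge, and the two questions concern the rate at 20% conversion.

- teal: substrate 1.5 M; reagent 1.5 M; free catalyst 3 mM; run made earlier
- flask: substrate 1.5 M; reagent 3.00 M; free catalyst 3.0 mM

teal run (percent of the substrate charged)

| time / min | product / % | substrate / % |
|---|---|---|
| 0.833 | 11.9 | 88.0 |
| 2.00 | 22.1 | 79.4 |
| 2.50 | 25.0 | 73.1 |
| 4.00 | 30.4 | 69.5 |

(scatter of a reading: 1 percentage point)

- apparent order in reagent when 20% of the substrate are converted (percent change of the rate of making product for one percent more reagent charged)
- factor on the rate of making product when 20% of the substrate are converted if free catalyst is charged twice over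

- on the list of suspects stand: substrate + free catalyst -> catalyst intermediate A; reagent + catalyst intermediate A -> catalyst intermediate B; catalyst intermediate B -> catalyst intermediate C; catalyst intermediate C -> free catalyst + product; catalyst intermediate A -> spent catalyst
- no earlier run changes the charge of free catalyst; that part of a forecast is a guess
- no earlier run changes the charge of reagent; that part of a forecast is a guess

In the teal run, product forms at 0.143 /min of the charge up to the first reading, but at 0.0360 /min between the last two, which is slower. Set against the product made, these two rates lie on a line that reaches zero at 35.0%. Substrate and reagent were charged equally, so this reading is also a share of the reagent. It is the quantity to carry: the reach, the share of the reagent charge turned into product where that line of rates ends. If catalyst intermediate A divides between reagent and spent catalyst, catalyst lost per product goes as one over reagent, and at the same charge of free catalyst the reach stays frozen when the reagent charge changes.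

One extreme version of the flask loses no catalyst, and doubling the catalyst then gives a factor of 2. The other keeps the teal ceiling, so 20% conversion costs 57.1% of the catalyst and doubling gives 3.33. My reckoning lies between them. Twice the reagent lifts the ceiling to 70.1% of the substrate, so 28.5% of the catalyst is reckoned lost at 20% conversion. A doubled charge loses the same amount, which gives two minus that share over one minus it, or 2.40. Saved catalyst contributes 0.400 to the reagent order in this reckoning, and since the teal run does not vary the reagent, any direct term on top of that stays unread.

The forecast gave 1.6 and 3, the latter “about 3 whichever species is the resting state”.

The flask gives an order of 0.43 and a factor of 2.31.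

    substrate + free catalyst → catalyst intermediate A (k = 1.99 /M/s)
    reagent + catalyst intermediate A → catalyst intermediate B (k = 5.86 /M/s)
    catalyst intermediate B → catalyst intermediate C (k = 8.07 /s)
    catalyst intermediate C → free catalyst + product (k = 8.85 /s)
    catalyst intermediate A → spent catalyst (k = 0.0398 /s)

At 30.0 min the flask holds 99.2% of its catalyst as spent catalyst and has used 35.5% of its reagent, close to the reach of 35.0%. The run with doubled catalyst gives 2.31, against 2.40 reckoned from the reach. Without the loss of catalyst intermediate A to spent catalyst, the flask's order falls from 0.43 to 0.098, a difference of 0.329.

All runs are calculated from invented constants, noise included.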